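**Plan**

- The retrosynthesis first cuts the C6–C7 sp–sp bond of the 5,7-diyne (C1 = carboxyl carbon), which gives hex-5-ynoic acid and 2-(heptadec-16-yn-1-yl)furan. It then cuts the C11–C12 sp3–sp3 bond of the chain and the bond from C23 to furan C2.
- The feature that makes the key event possible: C6 and C7 are both sp carbons, each the inner end of a triple bond (C5≡C6 and C7≡C8). Each half is therefore a terminal alkyne, and both acetylides can be bound to one and the same boron atom. An iodine-induced 1,2-shift from boron to carbon then makes C6–C7 with no 1-haloalkyne and no homocoupling.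
- Forward order: the furan ring is bought and lithiated at C2 (next to the ring oxygen), then alkylated with 1,12-dibromododecane. A silyl-capped C5 alkynyl Grignard reagent is joined by copper catalysis, and the silyl group is removed. The boron-templated coupling with hex-5-ynoic acid finishes the chain.
- The boron template is made in one step and leaves in the key step. The carboxylic acid is masked only as its lithium salt, so the key step should give the target directly.
- Stereochemistry: the target has no stereocentre and no stereogenic double bond, so nothing has to be set.

Key step: step 5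

Remark: the 3-methylbutan-2-yl (siamyl) ligands on boron are stereogenic and are used as the isomer mixture that hydroboration gives. They do not enter the target, so the boron compounds are written without configuration.

**Route**

Step 1
Reactants: 1 furan; 2 1,12-dibromododecane
Product: 4 2-(12-bromododecyl)furan, via furan-2-yllithium 3 (not isolated)
Conditions: n-BuLi (1.0 equiv), THF, 0 °C; then added to 2 (3 equiv), THF, −20 °C → rt
Reagents that add atoms: none
Why: n-BuLi lithiates furan at C2, next to the ring oxygen, and the heteroaryllithium should undergo SN2 alkylation at one end of the primary dibromide, whose threefold excess favours mono-substitution.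

Step 2
Reactants: 4 2-(12-bromododecyl)furan; 5 (5-chloropent-1-yn-1-yl)trimethylsilane
Product: 7 [17-(furan-2-yl)heptadec-1-yn-1-yl]trimethylsilane, via alkylmagnesium chloride 6 (not isolated)
Conditions: 5, Mg turnings, THF, reflux (1,2-dibromoethane to start); then 4, Li2CuCl4 (3 mol %), THF/NMP, −10 °C → rt
Reagents that add atoms: none
Why: a Kochi-type copper-catalysed sp3–sp3 cross-coupling of a primary alkylmagnesium chloride with a primary alkyl bromide should join C11 to C12, and neither the furan nor the silyl-capped alkyne reacts with the Grignard reagent.

Step 3
Reactants: 7 [17-(furan-2-yl)heptadec-1-yn-1-yl]trimethylsilane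
Product: 8 2-(heptadec-16-yn-1-yl)furan
Conditions: K2CO3, MeOH/THF, rt
Reagents that add atoms: none
Why: base-mediated methanolysis of the C(sp)–Si bond (protodesilylation of an alkynylsilane) should free the terminal alkyne under conditions that leave the furan untouched.

Step 4
Reactants: 9 borane–dimethyl sulfide complex; 10 2-methylbut-2-ene
Product: 12 methoxybis(3-methylbutan-2-yl)borane, via disiamylborane 11 (not isolated)
Conditions: 10 (2.0 equiv), THF, 0 °C; then MeOH (1.0 equiv), 0 °C → rt; used as a THF solution
Reagents that add atoms: methanol, CO
Why: hydroboration of the trisubstituted alkene stops at the dialkylborane for steric reasons, and alcoholysis of the remaining B–H bond should give the borinic ester that serves as the boron template.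

Step 5
Reactants: 8 2-(heptadec-16-yn-1-yl)furan; 12 methoxybis(3-methylbutan-2-yl)borane; 13 hex-5-ynoic acid
Product: 19 23-(furan-2-yl)tricosa-5,7-diynoic acid, via lithium acetylide 14 (not isolated), via lithium methoxyborate 15 (not isolated), via alkynylborane 16 (not isolated), via dilithio hexynoate 17 (not isolated), via lithium dialkynylborate 18 (not isolated)
Conditions: 8, n-BuLi (1.0 equiv), THF, −78 °C; 12, −78 °C; BF3·OEt2 (1.33 equiv), −78 °C; 17 [from 13, n-BuLi (2.0 equiv), THF/DMPU, −78 → 0 °C], −78 °C; I2 (1.0 equiv), THF, −78 °C → rt; aq. Na2S2O3, then aq. citric acid
Reagents that add atoms: none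
Why: The acetylide 14 adds to the borinic ester 12 and BF3·OEt2 removes the methoxide, so that the neutral alkynylborane 16 can accept the second, different acetylide 17 and give the borate 18, in which C6 and C7 of the future diyne are both bound to one boron atom; iodine then attacks the β-carbon of one alkynyl ligand, the other alkynyl ligand shifts from boron to the boron-bound carbon (1,2-metallate rearrangement) and makes the C6–C7 bond, and β-elimination of boron and iodine restores the triple bond. The closest known reaction type is the iodine-induced coupling of lithium dialkyldialkynylborates to unsymmetrical 1,3-diynes, a relative of the Zweifel reaction. No ring is closed and no stereocentre is formed. The step needs cross-coupling without homocoupling, which is secured because the two alkynyl groups are loaded one after the other on the same boron atom and the bond forms within that one borate; it needs migration of an alkynyl and not of an alkyl ligand, which the hindered secondary 3-methylbutan-2-yl groups secure by their low migratory aptitude; and it needs lithiation of the alkyne C–H and not of furan C5–H, which the large difference in acidity secures at −78 °C. The carboxyl group is carried as its lithium salt in 17 and 18, so that acidification on work-up should give the free acid 19 without a deprotection step.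

**Compound list**

1 | furan | c1ccoc1 | starting material
2 | 1,12-dibromododecane | BrCCCCCCCCCCCCBr | starting material
3 | furan-2-yllithium | [Li]c1ccco1 | intermediate
4 | 2-(12-bromododecyl)furan | BrCCCCCCCCCCCCc1ccco1 | intermediate
5 | (5-chloropent-1-yn-1-yl)trimethylsilane | C[Si](C)(C)C#CCCCCl | starting material
6 | [5-(trimethylsilyl)pent-4-yn-1-yl]magnesium chloride | C[Si](C)(C)C#CCCC[Mg]Cl | intermediate
7 | [17-(furan-2-yl)heptadec-1-yn-1-yl]trimethylsilane | C[Si](C)(C)C#CCCCCCCCCCCCCCCCc1ccco1 | intermediate
8 | 2-(heptadec-16-yn-1-yl)furan | C#CCCCCCCCCCCCCCCCc1ccco1 | intermediate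
9 | borane–dimethyl sulfide complex | [BH3-][S+](C)C | starting material
10 | 2-methylbut-2-ene | CC=C(C)C | starting material
11 | bis(3-methylbutan-2-yl)borane (disiamylborane) | CC(C)C(C)BC(C)C(C)C | intermediate
12 | methoxybis(3-methylbutan-2-yl)borane | COB(C(C)C(C)C)C(C)C(C)C | intermediate
13 | hex-5-ynoic acid | C#CCCCC(=O)O | starting material
14 | [17-(furan-2-yl)heptadec-1-yn-1-yl]lithium | [Li]C#CCCCCCCCCCCCCCCCc1ccco1 | intermediate
15 | lithium [17-(furan-2-yl)heptadec-1-yn-1-yl](methoxy)bis(3-methylbutan-2-yl)borate | [Li+].CO[B-](C#CCCCCCCCCCCCCCCCc1ccco1)(C(C)C(C)C)C(C)C(C)C | intermediate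
16 | [17-(furan-2-yl)heptadec-1-yn-1-yl]bis(3-methylbutan-2-yl)borane | CC(C)C(C)B(C#CCCCCCCCCCCCCCCCc1ccco1)C(C)C(C)C | intermediate
17 | lithium 6-lithiohex-5-ynoate | [Li+].[O-]C(=O)CCCC#C[Li] | intermediate
18 | dilithium (5-carboxylatopent-1-yn-1-yl)[17-(furan-2-yl)heptadec-1-yn-1-yl]bis(3-methylbutan-2-yl)borate | [Li+].[Li+].[O-]C(=O)CCCC#C[B-](C#CCCCCCCCCCCCCCCCc1ccco1)(C(C)C(C)C)C(C)C(C)C | intermediate
19 | 23-(furan-2-yl)tricosa-5,7-diynoic acid | O=C(O)CCCC#CC#CCCCCCCCCCCCCCCCc1ccco1 | target

**Count and risks**

Total step count: 5. Longest linear sequence: 4 steps (steps 1, 2, 3 and 5, from furan); step 4 is a one-step side branch.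

Steps most likely to fail:

1. Step 5. The dilithiated acid may be too poorly soluble to add cleanly to the alkynylborane, so the mixed borate forms incompletely. Alkynyl ligands may also scramble between boron atoms, which would open the way to homocoupled diynes. A siamyl ligand may migrate in competition with the alkynyl ligand, and iodine may induce lactonisation of the carboxylate onto the neighbouring triple bond. Fallback: this sets out from 8, with 13 as the source of the second partner, and comes back at 19. Bromination of the terminal alkyne of 13 with hypobromite (Br2, aq. KOH, 0 °C) should give 6-bromohex-5-ynoic acid F1. A Cadiot–Chodkiewicz coupling of 8 with F1 (CuCl cat., NH2OH·HCl, aq. n-BuNH2, MeOH/THF, 0 °C), which tolerates the free acid and leaves the furan alone, should then give 19.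

2. Step 2. The copper-catalysed coupling may be outrun by homocoupling of the Grignard reagent, by halogen–magnesium exchange followed by reduction, or by elimination of the bromide. Fallback: this sets out from 4 and comes back at 8, so that 7 and step 3 are bypassed. SN2 alkylation of pent-1-ynyllithium (pent-1-yne, n-BuLi, THF/DMPU, −78 °C → rt) with 4 should give 2-(heptadec-13-yn-1-yl)furan F2. An alkyne zipper isomerisation (KH, 1,3-diaminopropane, 0 °C → rt) should then move the triple bond along the three-carbon tail to the chain end and give 8 after aqueous quench.

3. Step 1. The furyllithium may alkylate both ends of the dibromide or act as a base and eliminate HBr, and the product may be hard to separate from the excess dibromide. Fallback: this sets out from 1 (as its lithio derivative 3) and comes back at 4. Silylation of commercial 12-bromododecan-1-ol (TBSCl, imidazole, DMF) should give (12-bromododecyloxy)(tert-butyl)dimethylsilane F3, an electrophile with only one reactive end. Alkylation of 3 with F3 (THF, 0 °C → rt) should give tert-butyl{[12-(furan-2-yl)dodecyl]oxy}dimethylsilane F4. Desilylation with tetrabutylammonium fluoride in THF should give 12-(furan-2-yl)dodecan-1-ol F5, and an Appel bromination (CBr4, PPh3, CH2Cl2, 0 °C) should give 4.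

**Further compounds**

F1 | step 5 | 6-bromohex-5-ynoic acid | O=C(O)CCCC#CBr
F2 | step 2 | 2-(heptadec-13-yn-1-yl)furan | CCCC#CCCCCCCCCCCCCc1ccco1
F3 | step 1 | (12-bromododecyloxy)(tert-butyl)dimethylsilane | CC(C)(C)[Si](C)(C)OCCCCCCCCCCCCBr
F4 | step 1 | tert-butyl{[12-(furan-2-yl)dodecyl]oxy}dimethylsilane | CC(C)(C)[Si](C)(C)OCCCCCCCCCCCCc1ccco1
F5 | step 1 | 12-(furan-2-yl)dodecan-1-ol | OCCCCCCCCCCCCc1ccco1
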